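The numbers in the tables were computed with constants of no real substance; the scatter is artificial.

Start from the end state and ask what the limiting reagent allows. If one reagent makes one target, the 0.700 equiv of reagent charged caps target at that fraction of the starting material, and the bench rule of thumb says a flask simply climbs to this cap.

the same everywhere: precatalyst 2.6 mol%

| charge | starting material | second substrate | reagent | remark | time |
|---|---|---|---|---|---|
| Saturday's | 0.20 M | 2 equiv | 0.70 equiv | run made earlier |  |
| Sunday's | 0.10 M | 2 equiv | 0.70 equiv | run made earlier |  |
| Thursday's | 0.40 M | 2 equiv | 0.70 equiv | run made earlier |  |
| Friday's | 0.20 M | 1 equiv | 0.70 equiv | run made earlier |  |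
| violet | 0.20 M | 2.00 equiv | 0.700 equiv | everything together in a closed stirred flask, run for 15 h | 15 h |
| amber | 0.20 M | 2.00 equiv (fed, over 7.50 h) | 0.700 equiv | a stirred flask in which second substrate is dosed at a steady rate over 7.50 h without added volume, worked up at 15 h | 15 h |
| green | 0.20 M | 2.00 equiv | 0.700 equiv | a single well-mixed tank run continuously and read at steady state, 15 h in it on average |  |
| ochre | 0.20 M (fed, over 7.50 h) | 2.00 equiv | 0.700 equiv | all but starting material at the start; starting material goes in evenly over 7.50 h, the run ends at 15 h | 15 h |

- Saturday's (time / h: target / %): 2.50: 4.5; 5.00: 14.6; 6.00: 19.3; 10.0: 35.9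
- Sunday's (time / h: target / %): 3.00: 3.7; 6.00: 11.9; 10.0: 24.6; 12.0: 31.6
- Thursday's (time / h: target / %): 3.00: 9.7; 6.00: 27.2; 10.0: 42.5; 12.0: 44.4
- Friday's (time / h: target / %): 1.00: 1.0; 2.00: 3.7; 5.00: 17.3; 12.0: 50.3

(each reading ± 0.3 percentage points)

- the stated concentrations are those of everything mixed, before any reaction; amounts are the same in each set-up
- the feed brings no volume worth counting
- the earlier runs were made in a closed, stirred flask

- the set-up with the highest amount of target at the outlet or at the end, in percent of the starting material put in ("none" if the first two lie within 2 percentage points) (violet / amber / green / ochre / none)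
- amount of target at the outlet or at the end, in percent of the starting material put in, violet
- amount of target at the outlet or at the end, in percent of the starting material put in, amber
- amount of target at the outlet or at the end, in percent of the starting material put in, green
- amount of target at the outlet or at the end, in percent of the starting material put in, ochre

Thursday's run marks the border of that rule. It reads 42.5% at 10.0 h and 44.4% at 12.0 h, a gain of just 1.9 percentage points, and it is slowing well below the cap. Dividing that last reading by the charge gives 0.634, and this reading bounds from below the reagent yield s: target formed per reagent spent. You divided by the whole charge, so any reagent still left in Thursday's flask makes the yield there larger than this reading. Friday's run, with 1 equiv of second substrate, has already reached 0.719 on the same division, more than Thursday's. Friday's run also has less starting material than Thursday's, so two settings differ, but suspect that s rises when less second substrate stands in the flask.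

Now reckon violet. It has Thursday's 2.00 equiv of second substrate, so if the split follows the ratio of the charges and violet spends its reagent as far as Thursday's run did, s gives a low mark of 44.4%. For a high mark, continue Saturday's last slope to 15 h, which gives 56.6%. My own reckoning takes the middle, 50.5%, and puts amber above violet: amber doses its second substrate, and Friday's 0.719 stood above Thursday's 0.634 with less of it in the flask.

The forecast, holding that “excess second substrate inhibits mildly”, names amber and gives 48% for violet, a little under my figure, then 52% for amber, 45% for green and 44% for ochre.

The flasks give 48.8% for violet, 52.6% for amber, 40.0% for green and 44.1% for ochre, so amber comes out highest.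

    reagent + catalyst intermediate A → free catalyst + target (k = 170 M⁻¹ h⁻¹)
    second substrate + free catalyst → spent catalyst (k = 0.200 M⁻¹ h⁻¹)
    precatalyst → free catalyst (k = 0.140 h⁻¹)
    reagent + catalyst intermediate B → free catalyst + second product (k = 63.0 M⁻¹ h⁻¹)
    second substrate + free catalyst ⇌ catalyst intermediate B (K = 1.60 M⁻¹, k = 1000 M⁻¹ h⁻¹)
    starting material + free catalyst ⇌ catalyst intermediate A (K = 66.0 M⁻¹, k = 51.0 M⁻¹ h⁻¹)

Amber still holds 5.5% of its reagent at 15.0 h, so its reagent yield is 0.795, above the 0.634 read from Thursday's run. The same flask as amber with 0.800 equiv of second substrate gives 60.3% with 4.4% of its reagent left, a reagent yield of 0.901.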